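**Plan**

1. Germacrane locants are used: ring C1–C10, lactone O on C6, C11 on C7 carrying C12 (C=O) and C13 (exocyclic CH2), C14 = CH3 on C10, C15 = CH2OH on C4. Retrosynthesis cuts the C8 ester, then the lactone C12–O bond (back to a 2-methylene-1,4-diol), then C6–C7.
2. The C6 carbinol, C7 and the C11=C13 methylene make up a 2-methylene homoallylic alcohol, the retron of a [2,3]-Wittig shift of an O6–C13 allyl ether. The ten-membered ring C1–C10 is therefore traced back to the 13-membered ether ring C3–C4=C5–C6–O–C13–C11=C7–C8–C9–C10=C1–C2.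
3. That ether is cut at O–C13 (Williamson) and C2–C3 (allyl sulfone alkylation) into fragment 14 (C7–C2 with C11–C13 and C14, from nerol) and fragment 22 (C3–C6 with C15, from but-2-yne-1,4-diol).
4. Forward: 14 and 22 are joined at C2–C3, the sulfone is removed, the 13-membered ether ring is closed, ring contraction gives the ten-membered carbocycle, oxidation of the C6/C12 diol closes the lactone ring, and C8 is acylated last.
5. Stereochemistry: C8 from D-proline-catalysed alpha-aminoxylation; C6 and C7 from the ring contraction under control of the C7=C11 geometry and of C8; the acyl stereocentre from (R)-Roche ester. Z-C1=C10 comes from nerol, C7=C11 from an E-selective Horner–Wadsworth–Emmons reaction, C4=C5 from trans-hydroalumination/iodination followed by Stille coupling.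

Key step: step 22

Remark: TBS = tert-butyldimethylsilyl, TBDPS = tert-butyldiphenylsilyl, PMB = 4-methoxybenzyl, THP = tetrahydropyran-2-yl; THP ethers are carried as mixtures at the acetal carbon and sulfone 23 as a mixture at C2 (both centres are removed later); lithiated, sodiated and aluminated forms of numbered compounds are treated as reactive states of those compounds.

**Route**

Step 1
Reactants: 1 trimethyl 2-phosphonoacrylate; 2 4-methoxybenzyl alcohol
Product: 3 PMB-oxymethyl phosphonoacetate, methyl 2-(dimethoxyphosphoryl)-3-[(4-methoxybenzyl)oxy]propanoate (racemic)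
Conditions: NaH, THF, 0 °C; then AcOH
Reagents that add atoms: none
Why: Oxa-Michael addition of the sodium alkoxide of 2 to the doubly activated vinylphosphonate gives a stabilised phosphonate carbanion that is simply protonated on quench.

Step 2
Reactants: 4 nerol
Product: 5 neryl chloride, (2Z)-1-chloro-3,7-dimethylocta-2,6-diene
Conditions: N-chlorosuccinimide, Me2S, CH2Cl2, −30 to 0 °C
Reagents that add atoms: N-chlorosuccinimide, O=C1CCC(=O)N1Cl
Why: Corey–Kim chlorination displaces the alkoxysulfonium ion by chloride in SN2 fashion, so the primary allylic chloride should form without allylic transposition or loss of the Z geometry.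

Step 3
Reactants: 5 neryl chloride
Product: 6 neryl phenyl sulfone, {[(2Z)-3,7-dimethylocta-2,6-dien-1-yl]sulfonyl}benzene
Conditions: PhSO2Na, DMF, rt
Reagents that add atoms: sodium benzenesulfinate, [Na+].[O-]S(=O)c1ccccc1
Why: S-alkylation of the sulfinate by the primary allylic chloride (SN2) installs the sulfonyl group that later stabilises the C2 carbanion.

Step 4
Reactants: 6 neryl phenyl sulfone
Product: 8 sulfonyl aldehyde (4Z)-4-methyl-6-(phenylsulfonyl)hex-4-enal, via terminal ozonide 7 (not isolated)
Conditions: O3, CH2Cl2, −78 °C (Sudan Red 7B end point); then PPh3, −78 °C to rt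
Reagents that add atoms: ozone, [O-][O+]=O
Why: Ozonolysis with reductive work-up should cleave the electron-rich terminal trisubstituted alkene first, because the other alkene is deactivated by the allylic sulfonyl group and ozone is dosed to an indicator end point.

Step 5
Reactants: 8 sulfonyl aldehyde; 3 PMB-oxymethyl phosphonoacetate
Product: 10 anilinooxy enoate methyl (2E,4S,6Z)-4-(anilinooxy)-2-{[(4-methoxybenzyl)oxy]methyl}-6-methyl-8-(phenylsulfonyl)octa-2,6-dienoate, via alpha-aminoxy aldehyde 9 (not isolated)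
Conditions: nitrosobenzene, D-proline (20 mol%), MeCN, −20 °C; then 3, LiCl, 1,8-diazabicyclo[5.4.0]undec-7-ene (DBU), 0 °C
Reagents that add atoms: nitrosobenzene, O=Nc1ccccc1
Why: Proline-catalysed alpha-aminoxylation (the carboxylic acid of the D-proline enamine directs the nitroso oxygen to the face giving (S)-C8) is followed in the same flask by a Masamune–Roush Horner–Wadsworth–Emmons olefination, which should place the ester (C13) trans and the CH2OPMB arm (C12) cis to C8.

Step 6
Reactants: 10 anilinooxy enoate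
Product: 11 hydroxy enoate, methyl (2E,4S,6Z)-4-hydroxy-2-{[(4-methoxybenzyl)oxy]methyl}-6-methyl-8-(phenylsulfonyl)octa-2,6-dienoate
Conditions: Zn dust, AcOH/THF, rt
Reagents that add atoms: none
Why: Dissolving-metal reduction cleaves the weak N–O bond and frees the C8 alcohol while the enoate, sulfone and PMB ether should be untouched; the hydroxyl is trans to the ester and cannot lactonise.

Step 7
Reactants: 11 hydroxy enoate
Product: 12 diol ester, methyl (2E,4S,6Z)-4-hydroxy-2-(hydroxymethyl)-6-methyl-8-(phenylsulfonyl)octa-2,6-dienoate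
Conditions: DDQ, CH2Cl2/pH 7 phosphate buffer, 0 °C
Reagents that add atoms: none
Why: Oxidative PMB cleavage (benzylic hydride abstraction, hydrolysis of the oxocarbenium ion in the wet medium) exposes the C12 alcohol so that no benzylic ether is carried into the later carbanion chemistry.

Step 8
Reactants: 12 diol ester
Product: 13 bis-TBS ester, methyl (2E,4S,6Z)-4-(TBS-oxy)-2-[(TBS-oxy)methyl]-6-methyl-8-(phenylsulfonyl)octa-2,6-dienoate
Conditions: TBSCl, imidazole, DMF, rt
Reagents that add atoms: tert-butyldimethylsilyl chloride, CC(C)(C)[Si](C)(C)Cl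
Why: Standard silylation gives a primary (C12) and a hindered secondary (C8) TBS ether that differ enough in lability to be removed one after the other at the end.

Step 9
Reactants: 13 bis-TBS ester
Product: 14 fragment alcohol (C7–C2 with C11–C13), (2Z,4S,6Z)-4-(TBS-oxy)-2-[(TBS-oxy)methyl]-6-methyl-8-(phenylsulfonyl)octa-2,6-dien-1-ol
Conditions: i-Bu2AlH, CH2Cl2, −78 °C
Reagents that add atoms: none
Why: 1,2-Reduction of the conjugated ester by the aluminium hydride gives the C13 allylic alcohol and should leave sulfone and silyl ethers intact.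

Step 10
Reactants: 15 but-2-yne-1,4-diol
Product: 16 mono-THP butynediol, 4-(tetrahydro-2H-pyran-2-yloxy)but-2-yn-1-ol
Conditions: 3,4-dihydro-2H-pyran, pyridinium p-toluenesulfonate (cat.), CH2Cl2, rt, 15 in excess
Reagents that add atoms: 3,4-dihydro-2H-pyran, C1=COCCC1
Why: Acid-catalysed acetalisation of one hydroxyl; an excess of the cheap diol favours mono-protection.

Step 11
Reactants: 16 mono-THP butynediol
Product: 17 Z iodo alcohol, (2Z)-3-iodo-4-(tetrahydro-2H-pyran-2-yloxy)but-2-en-1-ol
Conditions: NaAlH2(OCH2CH2OCH3)2, THF, 0 °C; then I2, −78 °C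
Reagents that add atoms: iodine, II
Why: Hydroxyl-directed trans-hydroalumination of the propargylic alcohol delivers hydride to C5 and aluminium to C4 in a five-membered alkoxyalanate, and iodinolysis with retention places iodine cis to the C6 carbinol, where C15 is needed.

Step 12
Reactants: 17 Z iodo alcohol
Product: 18 PMB iodo ether, 2-({(2Z)-2-iodo-4-[(4-methoxybenzyl)oxy]but-2-en-1-yl}oxy)tetrahydro-2H-pyran
Conditions: NaH, 4-methoxybenzyl chloride, Bu4NI (cat.), THF/DMF, 0 °C to rt
Reagents that add atoms: 4-methoxybenzyl chloride, COc1ccc(CCl)cc1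
Why: Williamson etherification masks the C6 alcohol with a group that survives the coupling chemistry and is later removed oxidatively.

Step 13
Reactants: 18 PMB iodo ether
Product: 19 hydroxymethyl alkene, (2E)-4-[(4-methoxybenzyl)oxy]-2-[(tetrahydro-2H-pyran-2-yloxy)methyl]but-2-en-1-ol
Conditions: Bu3SnCH2OH, Pd(PPh3)4 (cat.), 1,4-dioxane, 90 °C
Reagents that add atoms: (tributylstannyl)methanol, CCCC[Sn](CO)(CCCC)CCCC
Why: Stille coupling at zerovalent palladium transfers the hydroxymethyl group to the alkenyl iodide with retention of geometry, so C15 ends up cis to C6.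

Step 14
Reactants: 19 hydroxymethyl alkene
Product: 20 TBDPS ether, tert-butyl({(2Z)-4-[(4-methoxybenzyl)oxy]-2-[(tetrahydro-2H-pyran-2-yloxy)methyl]but-2-en-1-yl}oxy)diphenylsilane
Conditions: TBDPSCl, imidazole, CH2Cl2, rt
Reagents that add atoms: tert-butyl(chloro)diphenylsilane, CC(C)(C)[Si](Cl)(c1ccccc1)c1ccccc1
Why: Silylation of the primary C15 alcohol installs the most robust silyl ether of the route, which is kept until the last step.

Step 15
Reactants: 20 TBDPS ether
Product: 21 allylic alcohol, (2Z)-2-{[(tert-butyldiphenylsilyl)oxy]methyl}-4-[(4-methoxybenzyl)oxy]but-2-en-1-ol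
Conditions: pyridinium p-toluenesulfonate (cat.), MeOH, 40 °C
Reagents that add atoms: none
Why: Mild acid-catalysed transacetalisation removes only the THP group and frees the C3 alcohol.

Step 16
Reactants: 21 allylic alcohol
Product: 22 allylic bromide (fragment C3–C6 with C15), {[(2E)-2-(bromomethyl)-4-[(4-methoxybenzyl)oxy]but-2-en-1-yl]oxy}(tert-butyl)diphenylsilane
Conditions: CBr4, PPh3, CH2Cl2, 0 °C
Reagents that add atoms: tetrabromomethane, BrC(Br)(Br)Br
Why: Appel bromination converts the primary allylic alcohol into the bromide by SN2 displacement of the oxyphosphonium ion.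

Step 17
Reactants: 14 fragment alcohol; 22 allylic bromide
Product: 23 coupled sulfone, (2Z,4S,6Z,10Z)-4-(TBS-oxy)-2-[(TBS-oxy)methyl]-10-[(TBDPS-oxy)methyl]-12-[(4-methoxybenzyl)oxy]-6-methyl-8-(phenylsulfonyl)dodeca-2,6,10-trien-1-ol (mixture at C8 of the chain, which is germacrane C2)
Conditions: n-BuLi (2.1 equiv), THF, −78 °C; then 22, −78 to −40 °C
Reagents that add atoms: none
Why: Allyl sulfone alkylation: the alkoxide/sulfonyl carbanion dianion of 14 reacts at carbon with the primary allylic bromide (SN2) and forms the C2–C3 bond, the lithium alkoxide being a poor nucleophile at this temperature.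

Step 18
Reactants: 23 coupled sulfone
Product: 24 seco alcohol, (2Z,4S,6Z,10Z)-4-(TBS-oxy)-2-[(TBS-oxy)methyl]-10-[(TBDPS-oxy)methyl]-12-[(4-methoxybenzyl)oxy]-6-methyldodeca-2,6,10-trien-1-ol
Conditions: PdCl2[Ph2P(CH2)3PPh2] (cat.), LiBHEt3, THF, 0 °C
Reagents that add atoms: none
Why: Palladium-catalysed reductive desulfonylation: zerovalent palladium ionises the allylic sulfone and hydride is delivered to the less substituted allyl terminus C2, which should return the C1=C10 alkene in place and with its Z geometry.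

Step 19
Reactants: 24 seco alcohol
Product: 25 seco chloride (24 with the C13 hydroxyl replaced by chlorine)
Conditions: N-chlorosuccinimide, Me2S, CH2Cl2, −30 to 0 °C
Reagents that add atoms: N-chlorosuccinimide, O=C1CCC(=O)N1Cl
Why: Corey–Kim chlorination turns the C13 allylic alcohol into the primary allylic chloride under neutral conditions that spare silyl and PMB ethers.

Step 20
Reactants: 25 seco chloride
Product: 26 chloro alcohol (25 with the PMB ether cleaved to the C6 alcohol)
Conditions: DDQ, CH2Cl2/pH 7 phosphate buffer, 0 °C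
Reagents that add atoms: none
Why: Oxidative PMB cleavage frees the C6 alcohol while the silyl ethers and the allylic chloride should be inert.

Step 21
Reactants: 26 chloro alcohol
Product: 27 13-membered bis-allylic ether (ring C3–C4=C5–C6–O–C13–C11=C7–C8–C9–C10=C1–C2; CH2OTBDPS on C4, CH2OTBS on C11, (8S)-OTBS, CH3 on C10)
Conditions: NaH, Bu4NI (cat.), THF, 50 °C, slow addition (high dilution)
Reagents that add atoms: none
Why: Intramolecular Williamson etherification: the C6 alkoxide displaces the allylic chloride at C13 (13-exo-tet, iodide catalysis), and high dilution favours ring closure over oligomerisation.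

Step 22
Reactants: 27 13-membered bis-allylic ether
Product: 28 ten-membered homoallylic alcohol ((6R,7S,8S) in germacrane locants: 6-OH, 7-[3-(TBS-oxy)prop-1-en-2-yl], 8-OTBS, 4-CH2OTBDPS, 10-CH3)
Conditions: n-BuLi, THF, −78 to −30 °C; aq. NH4Cl
Reagents that add atoms: none
Why: n-BuLi removes a proton from C6, the alpha-oxy allylic CH2 next to the unsubstituted C5–H, and the lithio ether rearranges by a suprafacial [2,3]-sigmatropic (Wittig) shift through a five-membered envelope transition state made of C6, O, C13, C11 and C7, so that C6–C7 forms, O–C13 breaks and C11=C13 becomes the exocyclic methylene. The closest known reaction type is the [2,3]-Wittig ring contraction of 13-membered bis-allylic ethers to ten-membered germacrane carbocycles. The ten-membered ring closes by transannular ring contraction, C6 bonding to C7 across the 13-membered ring. The C6/C7 relationship is controlled by the C7=C11 geometry (C8 trans to C13) together with the exo position of the C5 vinyl substituent in the envelope, which should give the anti arrangement needed for the trans lactone. The face relative to C8 is controlled by allylic 1,3-strain between the C12 silyloxymethyl group and C8, which keeps H8 in the alkene plane and lets C6, tethered through C9, add to the C7 face away from the C8 silyloxy group. The step needs deprotonation at C6 and not at C13, C12 or C15: C13 is flanked by the fully substituted C11, the silyloxymethylenes are shielded by their bulky silyl groups, and the low temperature should suppress the [1,2]-shift and loss of silanolate from the C6 anion.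

Step 23
Reactants: 28 ten-membered homoallylic alcohol
Product: 29 2-methylene-1,4-diol (28 with the C12 TBS ether cleaved)
Conditions: HF·pyridine, pyridine, THF, 0 °C
Reagents that add atoms: none
Why: Buffered fluoride desilylation should remove the unhindered primary allylic TBS ether well before the hindered secondary TBS ether at C8 and the TBDPS ether at C15.

Step 24
Reactants: 29 2-methylene-1,4-diol
Product: 32 silylated methylene lactone (6,12-olide; C8-OTBS; C15-OTBDPS), via hydroxy enal 30 (not isolated), via lactol 31 (not isolated)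
Conditions: 2,2,6,6-tetramethylpiperidin-1-oxyl (TEMPO, cat.), PhI(OAc)2, CH2Cl2, rt
Reagents that add atoms: none
Why: Oxidative lactonisation: the oxoammonium oxidant takes the primary allylic C12 alcohol to the enal, the C6 hydroxyl closes the five-membered lactol, and a second oxidation gives the alpha-methylene lactone, trans-fused as fixed by C6 and C7.

Step 25
Reactants: 32 silylated methylene lactone
Product: 33 C8 alcohol (32 with the C8 TBS ether cleaved)
Conditions: HF·pyridine, pyridine, THF, 0 °C to rt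
Reagents that add atoms: none
Why: Longer exposure to buffered HF·pyridine should cleave the secondary TBS ether while the more stable TBDPS ether stays, and the non-basic medium spares the methylene lactone and the 1,5-diene.

Step 26
Reactants: 34 Roche ester, methyl (R)-3-hydroxy-2-methylpropanoate
Product: 35 TBS Roche ester, methyl (R)-3-(TBS-oxy)-2-methylpropanoate
Conditions: TBSCl, imidazole, CH2Cl2, rt
Reagents that add atoms: tert-butyldimethylsilyl chloride, CC(C)(C)[Si](C)(C)Cl
Why: Silylation protects the primary hydroxyl so that the acid can later be activated without self-condensation.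

Step 27
Reactants: 35 TBS Roche ester
Product: 36 TBS Roche acid, (R)-3-(TBS-oxy)-2-methylpropanoic acid
Conditions: LiOH, THF/H2O, 0 °C; then 1 M HCl
Reagents that add atoms: lithium hydroxide, [Li+].[OH-]
Why: Saponification at low temperature gives the acid; the alpha-stereocentre bears no strongly acidifying group and should not epimerise.

Step 28
Reactants: 33 C8 alcohol; 36 TBS Roche acid
Product: 37 bis-silyl ester (C8 (R)-3-(TBS-oxy)-2-methylpropanoate of 33)
Conditions: N,N′-dicyclohexylcarbodiimide, 4-(dimethylamino)pyridine (cat.), CH2Cl2, 0 °C to rt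
Reagents that add atoms: none
Why: Steglich esterification acylates the secondary C8 alcohol through the acylpyridinium ion under neutral conditions, with retention at C8 and at the acyl alpha-carbon.

Step 29
Reactants: 37 bis-silyl ester
Product: 38 target, [(3aR,4S,6Z,10Z,11aR)-10-(hydroxymethyl)-6-methyl-3-methylidene-2-oxo-3a,4,5,8,9,11a-hexahydrocyclodeca[b]furan-4-yl] (2R)-3-hydroxy-2-methylpropanoate
Conditions: HF·pyridine, pyridine, THF, 0 °C to rt
Reagents that add atoms: none
Why: Fluoride-mediated desilylation removes the TBDPS and the primary TBS ether under buffered, non-basic conditions that should spare the methylene lactone, the beta-hydroxy ester and the acid-sensitive 1,5-diene.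

**Compound list**

1 | trimethyl 2-phosphonoacrylate (methyl 2-(dimethoxyphosphoryl)prop-2-enoate) | C=C(C(=O)OC)P(=O)(OC)OC | starting material
2 | 4-methoxybenzyl alcohol | COc1ccc(CO)cc1 | starting material
3 | PMB-oxymethyl phosphonoacetate, methyl 2-(dimethoxyphosphoryl)-3-[(4-methoxybenzyl)oxy]propanoate | COC(=O)C(COCc1ccc(OC)cc1)P(=O)(OC)OC | intermediate
4 | nerol | CC(C)=CCC/C(C)=C\CO | starting material
5 | neryl chloride | CC(C)=CCC/C(C)=C\CCl | intermediate
6 | neryl phenyl sulfone | CC(C)=CCC/C(C)=C\CS(=O)(=O)c1ccccc1 | intermediate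
7 | terminal ozonide (3,3-dimethyl-1,2,4-trioxolane bearing the (3Z)-3-methyl-5-(phenylsulfonyl)pent-3-enyl chain on C5) | CC1(C)OOC(CC/C(C)=C\CS(=O)(=O)c2ccccc2)O1 | intermediate
8 | sulfonyl aldehyde, (4Z)-4-methyl-6-(phenylsulfonyl)hex-4-enal | O=CCC/C(C)=C\CS(=O)(=O)c1ccccc1 | intermediate
9 | alpha-aminoxy aldehyde, (2S,4Z)-2-(anilinooxy)-4-methyl-6-(phenylsulfonyl)hex-4-enal | O=C[C@@H](ONc1ccccc1)C/C(C)=C\CS(=O)(=O)c1ccccc1 | intermediate
10 | anilinooxy enoate, methyl (2E,4S,6Z)-4-(anilinooxy)-2-{[(4-methoxybenzyl)oxy]methyl}-6-methyl-8-(phenylsulfonyl)octa-2,6-dienoate | COC(=O)/C(COCc1ccc(OC)cc1)=C/[C@@H](ONc1ccccc1)C/C(C)=C\CS(=O)(=O)c1ccccc1 | intermediate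
11 | hydroxy enoate | COC(=O)/C(COCc1ccc(OC)cc1)=C/[C@@H](O)C/C(C)=C\CS(=O)(=O)c1ccccc1 | intermediate
12 | diol ester | COC(=O)/C(CO)=C/[C@@H](O)C/C(C)=C\CS(=O)(=O)c1ccccc1 | intermediate
13 | bis-TBS ester | COC(=O)/C(CO[Si](C)(C)C(C)(C)C)=C/[C@@H](O[Si](C)(C)C(C)(C)C)C/C(C)=C\CS(=O)(=O)c1ccccc1 | intermediate
14 | fragment alcohol (C7–C2 with C11–C13) | OC/C(CO[Si](C)(C)C(C)(C)C)=C/[C@@H](O[Si](C)(C)C(C)(C)C)C/C(C)=C\CS(=O)(=O)c1ccccc1 | intermediate
15 | but-2-yne-1,4-diol | OCC#CCO | starting material
16 | mono-THP butynediol | OCC#CCOC1CCCCO1 | intermediate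
17 | Z iodo alcohol | OC/C=C(\I)COC1CCCCO1 | intermediate
18 | PMB iodo ether | COc1ccc(COC/C=C(\I)COC2CCCCO2)cc1 | intermediate
19 | hydroxymethyl alkene (CH2OH cis to the CH2OPMB arm) | COc1ccc(COC/C=C(\CO)COC2CCCCO2)cc1 | intermediate
20 | TBDPS ether | COc1ccc(COC/C=C(\CO[Si](c2ccccc2)(c2ccccc2)C(C)(C)C)COC2CCCCO2)cc1 | intermediate
21 | allylic alcohol | COc1ccc(COC/C=C(\CO[Si](c2ccccc2)(c2ccccc2)C(C)(C)C)CO)cc1 | intermediate
22 | allylic bromide (fragment C3–C6 with C15) | COc1ccc(COC/C=C(\CO[Si](c2ccccc2)(c2ccccc2)C(C)(C)C)CBr)cc1 | intermediate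
23 | coupled sulfone (C2 epimers) | OC/C(CO[Si](C)(C)C(C)(C)C)=C/[C@@H](O[Si](C)(C)C(C)(C)C)C/C(C)=C\C(S(=O)(=O)c1ccccc1)C/C(CO[Si](c1ccccc1)(c1ccccc1)C(C)(C)C)=C/COCc1ccc(OC)cc1 | intermediate
24 | seco alcohol | OC/C(CO[Si](C)(C)C(C)(C)C)=C/[C@@H](O[Si](C)(C)C(C)(C)C)C/C(C)=C\CC/C(CO[Si](c1ccccc1)(c1ccccc1)C(C)(C)C)=C/COCc1ccc(OC)cc1 | intermediate
25 | seco chloride | ClC/C(CO[Si](C)(C)C(C)(C)C)=C/[C@@H](O[Si](C)(C)C(C)(C)C)C/C(C)=C\CC/C(CO[Si](c1ccccc1)(c1ccccc1)C(C)(C)C)=C/COCc1ccc(OC)cc1 | intermediate
26 | chloro alcohol | ClC/C(CO[Si](C)(C)C(C)(C)C)=C/[C@@H](O[Si](C)(C)C(C)(C)C)C/C(C)=C\CC/C(CO[Si](c1ccccc1)(c1ccccc1)C(C)(C)C)=C/CO | intermediate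
27 | 13-membered bis-allylic ether (C3 trans to C6, C13 trans to C8, C2 cis to C9; 8S) | C1/C(CO[Si](c2ccccc2)(c2ccccc2)C(C)(C)C)=C/COC/C(CO[Si](C)(C)C(C)(C)C)=C/[C@@H](O[Si](C)(C)C(C)(C)C)C/C(C)=C\C1 | intermediate
28 | ten-membered homoallylic alcohol | O[C@@H]1/C=C(\CO[Si](c2ccccc2)(c2ccccc2)C(C)(C)C)CC/C=C(/C)C[C@H](O[Si](C)(C)C(C)(C)C)[C@H]1C(=C)CO[Si](C)(C)C(C)(C)C | intermediate
29 | 2-methylene-1,4-diol | O[C@@H]1/C=C(\CO[Si](c2ccccc2)(c2ccccc2)C(C)(C)C)CC/C=C(/C)C[C@H](O[Si](C)(C)C(C)(C)C)[C@H]1C(=C)CO | intermediate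
30 | hydroxy enal | O[C@@H]1/C=C(\CO[Si](c2ccccc2)(c2ccccc2)C(C)(C)C)CC/C=C(/C)C[C@H](O[Si](C)(C)C(C)(C)C)[C@H]1C(=C)C=O | intermediate
31 | lactol (mixture at C12) | C=C1C(O)O[C@@H]2/C=C(\CO[Si](c3ccccc3)(c3ccccc3)C(C)(C)C)CC/C=C(/C)C[C@H](O[Si](C)(C)C(C)(C)C)[C@@H]12 | intermediate
32 | silylated methylene lactone | C=C1C(=O)O[C@@H]2/C=C(\CO[Si](c3ccccc3)(c3ccccc3)C(C)(C)C)CC/C=C(/C)C[C@H](O[Si](C)(C)C(C)(C)C)[C@@H]12 | intermediate
33 | C8 alcohol | C=C1C(=O)O[C@@H]2/C=C(\CO[Si](c3ccccc3)(c3ccccc3)C(C)(C)C)CC/C=C(/C)C[C@H](O)[C@@H]12 | intermediate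
34 | Roche ester, methyl (R)-3-hydroxy-2-methylpropanoate | COC(=O)[C@H](C)CO | starting material
35 | TBS Roche ester | COC(=O)[C@H](C)CO[Si](C)(C)C(C)(C)C | intermediate
36 | TBS Roche acid | OC(=O)[C@H](C)CO[Si](C)(C)C(C)(C)C | intermediate
37 | bis-silyl ester | C=C1C(=O)O[C@@H]2/C=C(\CO[Si](c3ccccc3)(c3ccccc3)C(C)(C)C)CC/C=C(/C)C[C@H](OC(=O)[C@H](C)CO[Si](C)(C)C(C)(C)C)[C@@H]12 | intermediate
38 | target | C=C1C(=O)O[C@@H]2/C=C(\CO)CC/C=C(/C)C[C@H](OC(=O)[C@H](C)CO)[C@@H]12 | target

**Step count and risks**

Total steps: 29. Longest linear sequence: 19 (steps 2–9, 17–25, 28, 29).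

Most likely to fail:

1. Step 22. The base may deprotonate C13 or a silyloxymethylene instead of C6, the C6 anion may lose silanolate from C15 or undergo a [1,2]-shift, or the facial preference relative to C8 may be weak. Fallback, setting out from 26: oxidation of the C6 alcohol with MnO2 would give the chloro enal F1. CrCl2 in THF under high dilution would then turn the allylic chloride into an allylchromium species that adds through its gamma carbon C7 to the C6 aldehyde (intramolecular Nozaki–Hiyama–Kishi allylation). This forms the same C6–C7 bond and C11=C13 methylene, should favour the same anti C6/C7 relationship, and comes back to the route at 28.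

2. Step 5. Olefination by the alpha-substituted phosphonate may be slow enough for the base-labile aminoxy aldehyde to epimerise at C8, the phosphonate anion may lose the PMB-oxy group by retro-Michael reaction, and E selectivity may be incomplete. Fallback, setting out from 8: the aminoxylation mixture would be reduced in the same flask with NaBH4 to the aminoxy alcohol F2. Zn/AcOH would give the diol F3, TBSCl/imidazole the bis-TBS ether F4, and HF·pyridine would cleave the primary silyl ether to the alcohol F5. Dess–Martin oxidation would give the configurationally more robust alpha-silyloxy aldehyde F6, which is olefinated separately with 3 (LiCl, i-Pr2NEt) to the enoate F7. DDQ would give the alcohol F8, and silylation with TBSCl comes back to the route at 13.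

3. Step 21. Bimolecular etherification may outrun ring closure because the electrophilic carbon C13 is flanked by the silyloxymethyl group, and SN2′ attack at C7 may interfere. Fallback, setting out from 24: the C13 alcohol would be masked with Et3SiCl/imidazole as the triethylsilyl ether F9, and DDQ would free the C6 alcohol F10. CBr4/PPh3 would give the C6 bromide F11, and HF·pyridine at −10 °C would cleave only the triethylsilyl ether to the bromo alcohol F12. NaH under high dilution would then close the ring by attack of the C13 alkoxide on the unhindered C6 bromide, so that the O–C6 bond is formed instead of O–C13; this comes back to the route at 27.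

Further compounds
F1 | step 22 | chloro enal (26 with the C6 alcohol oxidised to the aldehyde) | ClC/C(CO[Si](C)(C)C(C)(C)C)=C/[C@@H](O[Si](C)(C)C(C)(C)C)C/C(C)=C\CC/C(CO[Si](c1ccccc1)(c1ccccc1)C(C)(C)C)=C/C=O
F2 | step 5 | aminoxy alcohol, (2S,4Z)-2-(anilinooxy)-4-methyl-6-(phenylsulfonyl)hex-4-en-1-ol | OC[C@@H](ONc1ccccc1)C/C(C)=C\CS(=O)(=O)c1ccccc1
F3 | step 5 | diol, (2S,4Z)-4-methyl-6-(phenylsulfonyl)hex-4-ene-1,2-diol | OC[C@@H](O)C/C(C)=C\CS(=O)(=O)c1ccccc1
F4 | step 5 | bis-TBS ether of F3 | CC(C)(C)[Si](C)(C)OC[C@@H](O[Si](C)(C)C(C)(C)C)C/C(C)=C\CS(=O)(=O)c1ccccc1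
F5 | step 5 | alcohol, (2S,4Z)-2-(TBS-oxy)-4-methyl-6-(phenylsulfonyl)hex-4-en-1-ol | OC[C@@H](O[Si](C)(C)C(C)(C)C)C/C(C)=C\CS(=O)(=O)c1ccccc1
F6 | step 5 | alpha-silyloxy aldehyde, (2S,4Z)-2-(TBS-oxy)-4-methyl-6-(phenylsulfonyl)hex-4-enal | O=C[C@@H](O[Si](C)(C)C(C)(C)C)C/C(C)=C\CS(=O)(=O)c1ccccc1
F7 | step 5 | enoate, methyl (2E,4S,6Z)-4-(TBS-oxy)-2-{[(4-methoxybenzyl)oxy]methyl}-6-methyl-8-(phenylsulfonyl)octa-2,6-dienoate | COC(=O)/C(COCc1ccc(OC)cc1)=C/[C@@H](O[Si](C)(C)C(C)(C)C)C/C(C)=C\CS(=O)(=O)c1ccccc1
F8 | step 5 | alcohol, methyl (2E,4S,6Z)-4-(TBS-oxy)-2-(hydroxymethyl)-6-methyl-8-(phenylsulfonyl)octa-2,6-dienoate | COC(=O)/C(CO)=C/[C@@H](O[Si](C)(C)C(C)(C)C)C/C(C)=C\CS(=O)(=O)c1ccccc1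
F9 | step 21 | triethylsilyl ether (24 silylated at the C13 hydroxyl) | CC[Si](CC)(CC)OC/C(CO[Si](C)(C)C(C)(C)C)=C/[C@@H](O[Si](C)(C)C(C)(C)C)C/C(C)=C\CC/C(CO[Si](c1ccccc1)(c1ccccc1)C(C)(C)C)=C/COCc1ccc(OC)cc1
F10 | step 21 | C6 alcohol (F9 without the PMB group) | CC[Si](CC)(CC)OC/C(CO[Si](C)(C)C(C)(C)C)=C/[C@@H](O[Si](C)(C)C(C)(C)C)C/C(C)=C\CC/C(CO[Si](c1ccccc1)(c1ccccc1)C(C)(C)C)=C/CO
F11 | step 21 | C6 bromide | CC[Si](CC)(CC)OC/C(CO[Si](C)(C)C(C)(C)C)=C/[C@@H](O[Si](C)(C)C(C)(C)C)C/C(C)=C\CC/C(CO[Si](c1ccccc1)(c1ccccc1)C(C)(C)C)=C/CBr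
F12 | step 21 | bromo alcohol (C13 hydroxyl free, C6 bromide) | OC/C(CO[Si](C)(C)C(C)(C)C)=C/[C@@H](O[Si](C)(C)C(C)(C)C)C/C(C)=C\CC/C(CO[Si](c1ccccc1)(c1ccccc1)C(C)(C)C)=C/CBr
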